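All runs stem from a simulated flask for substances that don't exist, noise included.

I had no constants for any step, so I looked for a number from which time drops out.

| flask | solid substrate | free catalyst | remark | time |
|---|---|---|---|---|
| spring | 14 mM | 0.49 mM | run made earlier |  |
| winter | 14 mM | 0.77 mM | run made earlier |  |
| summer | 28 mM | 0.35 mM | run made earlier |  |
| flask | 14 mM | 0.35 mM |  | 40 h |

| run | time / h | target / % | isomer of the product / % |
|---|---|---|---|
| spring | 3.00 | 4.9 | 0.8 |
| spring | 6.00 | 6.9 | 2.5 |
| spring | 10.0 | 8.2 | 4.2 |
| spring | 15.0 | 8.6 | 5.8 |
| spring | 20.0 | 8.8 | 6.9 |
| spring | 25.0 | 9.0 | 7.0 |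
| winter | 3.00 | 4.9 | 0.8 |
| winter | 6.00 | 7.3 | 2.1 |
| winter | 10.0 | 8.0 | 4.3 |
| winter | 15.0 | 9.0 | 5.7 |
| winter | 20.0 | 9.4 | 6.6 |
| winter | 25.0 | 9.4 | 7.5 |
| summer | 2.00 | 2.1 | 0.4 |
| summer | 6.00 | 3.1 | 1.0 |
| summer | 12.0 | 4.1 | 2.3 |
| summer | 15.0 | 4.4 | 2.7 |
| summer | 25.0 | 4.8 | 3.3 |

(standard deviation of a reading: 0.3 percentage points)

- share of target in target plus isomer of the product at 1.0 h
- share of target in target plus isomer of the product at 40 h
- which of target and isomer of the product there is more of at 40 h

- given per volume of solution although it is solid: solid substrate
- reactions considered so far: starting material <-> target; target <-> isomer of the product; isomer of the product + free catalyst <-> starting material + free catalyst; free catalyst -> spent catalyst; solid substrate <-> starting material; starting material + free catalyst <-> idle complex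
- at the start none of the solid substrate is in solution

Divide the rate of target becoming isomer of the product by the rate of the way back. With both ways first order, that step has no net turnover when the quotient reaches one, and isomer per target then stands at a fixed value, the mark of thermodynamic control. The last readings of spring and winter, pooled, put this balance ratio at 0.788, so I reckoned the share of target in this flask at 40 h at 55.9%, if the ratio had arrived there by then.

But the last readings of summer give 0.688. Its target reading is about half the size of spring's, though, so the same scatter of 0.3 percentage points weighs about twice as much, and I left it out of the pool.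

But the road from isomer of the product through free catalyst to starting material might hold the ratio off. Yet spring and winter, which differ in catalyst by a factor of 1.57, read 0.778 and 0.798, and I saw no effect beyond the scatter.

But the ratio might still be climbing, since the same pool gave 0.742 at 20.0 h. A further rise of that size gives 0.834, still less than one, and a share of 54.5%, so I expected target ahead in this flask.

The balance ratio says nothing about early times. Spring's share reads 86.0% at 3.00 h, and isomer of the product follows target, so I expected a higher share at 1.0 h.

The forecast gave 95% (range 91% to 98%) at 1.0 h and 54% (range 50% to 59%) at 40 h, with target leading: “Target stays slightly ahead, though not by much”. My share at 40 h differs from its number but lies inside its range.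

The flask gave 91.7% at 1.0 h and 55.5% at 40 h, with target ahead.

    starting material ⇌ target (K = 0.263, k = 3.32 × 10⁻⁴ s⁻¹)
    target ⇌ isomer of the product (K = 0.809, k = 3.34 × 10⁻⁵ s⁻¹)
    isomer of the product + free catalyst ⇌ starting material + free catalyst, rate k3*[free catalyst]*[isomer of the product] forward; the back reaction follows from the equilibrium constant (k = 0.147 M⁻¹ s⁻¹)
    free catalyst → spent catalyst (k = 3.84 × 10⁻⁴ s⁻¹)
    solid substrate ⇌ starting material, rate k5*(cs5 - [starting material]) while solid is left; crystals form when [starting material] > cs5 (solubility = 4.90 mM, k = 1.06 × 10⁻⁴ s⁻¹)
    starting material + free catalyst ⇌ idle complex, settled at all times (K = 39.4 M⁻¹)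

In the flask, free catalyst was down to 0.525% of its charge at 4.00 h, while solid substrate went on dissolving, from 68.7% then to 50.1% at 20.0 h, and target turned into isomer of the product with a forward half-life of 5.8 h. At 40.0 h the flask held target at 9.19% and isomer of the product at 7.37%, which is 0.802 isomer per target against the balance ratio of 0.788 read from spring and winter. The neighbour flask, charged with 0.88 mM of free catalyst, had a share of 87.4% at 1.0 h, and against the 55.9% from the balance ratio it ended at 55.5%.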